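Between 50.0 s and 60.0 s the target in this flask rose by just 1.1 percentage points, against a scatter of 1 point per reading, so one step between rows tells us little and we read wider windows. The question concerns the same flask, followed further.

| flask | starting material | partner | second substrate | remark | time |
|---|---|---|---|---|---|
| theta | 20 mM | 50 mM | 100 mM | the very flask that is asked about, followed so far |  |
| flask | 20 mM | 50.0 mM | 100 mM |  | 2.0 min |

theta run (percent of the starting material charged)

| time / s | starting material / % | isomer of the product / % | target / % |
|---|---|---|---|
| 10.0 | 73.9 | 0.5 | 24.4 |
| 12.0 | 69.7 | 2.7 | 26.3 |
| 20.0 | 55.8 | 3.8 | 37.1 |
| 30.0 | 44.2 | 9.2 | 47.8 |
| 50.0 | 30.7 | 15.0 | 58.1 |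
| 60.0 | 21.2 | 20.0 | 59.2 |

(standard deviation of a reading: 1 percentage point)

* where most of what was charged as starting material, at 2.0 min is found (starting material / target / isomer of the product)
* the largest share itself, whichever of these holds it, in percent of the starting material charged

Set the columns against each other. At 60.0 s the three species add up to 100% of the charge, so on this reading the material stays among them. The first row has target at 24.4% and isomer at 0.5%, so we take the isomer as coming from target. Starting material lost in a window is then what target receives, and isomer gained is what target gives up.

From 30.0 s to 60.0 s those amounts are 23 points and 11 points, a ratio of 2.13. This ratio, starting material lost over isomer gained in one window, we call the handover ratio m: with the material held among these three species, target climbs while m stands above one and crests where m reaches one. The rows from 10.0 s to 30.0 s give 3.41, so on these scattered readings m is falling.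

If the fall continues in the same proportion, m reaches one near 85.1 s, a rough reading but earlier than 2.0 min. We therefore expect target to have crested and to stand near its last reading, 59.2%, and so to hold most, with the remaining 40.8% of the charge, less than that, shared by isomer and starting material.

The forecast also names target, but at 50%, lower than our figure: “target should still lead, but not by much”.

The flask gives target at 61.4%, with isomer at 31.4% and starting material at 7.19%.

    starting material + partner → target (k = 0.630 /M/s)
    second substrate + partner → second product (k = 0.00660 /M/s)
    target → over-reaction product (k = 3.40 × 10⁻⁶ /s)
    target ⇌ isomer of the product (K = 0.660, k = 0.0100 /s)

Over the flask's second minute m is 1.18, down from 2.13, and target rises from 59.0% to 61.4%. Taken as net rates at one moment in this flask, target is made 3.96 times as fast as it is used up at 0.372 min, and that ratio is 0.939 at 2.00 min. In the neighbour flask with 12 mM of partner, the same ratio of net rates at 2.0 min is 1.63, still above one, and starting material holds most there, at 60.5%, with target at 27.1%.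

(The data are calculated on assumed constants; noise was put on by code.)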